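**Plan**

1. Route locants: C1(OAng)–C2H2–C3(Me)=C4H–C5(OAng)–C6(Me, fusion)–C7H(OH)–C8H2–C9(OH)(iPr)–C10H (fusion, bonded to C1 and C6); α is the face of the C6 methyl, β the face of H‑10.
2. Cuts, in order: both ester O–acyl bonds; C8–H/C9–O back to a C8–C9 epoxide and then to the allylic alcohol C7(OH)–C8=C9(iPr); the C8=C9 bond of the cyclopentene (metathesis); C10–C9 and C6–C7 (conjugate addition/aldol on a cyclohepta‑2,6‑dienone); C3=C4 (metathesis) and C6–C10 (amide enolate + epoxide).
3. Forward: (S)‑epichlorohydrin → acyclic dienone → seven‑membered ring → cross‑conjugated dienone 12 → both side chains in one flask → five‑membered ring closed last → oxygen at C9, hydroxyl at C5, two angelates.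
4. Stereochemistry: C1 from (S)‑epichlorohydrin; C10 by conjugate addition anti to the C1 silyloxy group; C6 by enolate attack anti to the new C10 substituent; C7 from the chair aldol transition state; C9 by C7‑hydroxyl‑directed epoxidation followed by hydride at C8; C5 by C7‑hydroxyl‑directed anti reduction.
5. Enabling feature: in the cyclopentane ring C6–C7–C8–C9–C10 the carbinols C7 and C9 are 1,3 across the C8 methylene, so a C8=C9 alkene next to the C7 hydroxyl is the direct precursor of the cis‑diol. C8=C9 touches neither fusion atom, so the trans C6/C10 relationship can be fixed on the cycloheptene first.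

Key step: step 9

Remark: the SMILES is read as the (1R,3R,3aS,4S,8R,8aR) enantiomer with a trans ring fusion; the α‑methyl carbon of 6, 7, 9 and 10 is left undefined (epimer mixtures) because step 6 makes it sp2.

**Route**

Step 1
Reactants: 1 (S)-epichlorohydrin; 2 isopropenylmagnesium bromide
Product: 4 (2S)-2-(2-methylprop-2-en-1-yl)oxirane, via chlorohydrin 3 (not isolated)
Conditions: 2 (1.2 equiv), CuI (10 mol%), THF, −40 °C; then aq. NaOH, Et2O, rt
Reagents that add atoms: none
Why: Copper‑catalysed Grignard opening of the epoxide at its CH2 terminus and Williamson closure of the chlorohydrin should leave the C–O bond at the stereocentre untouched, so the configuration of 1 is carried into 4.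

Step 2
Reactants: 4 (2S)-2-(2-methylprop-2-en-1-yl)oxirane; 5 4-propanoylmorpholine
Product: 6 (4R)-4-hydroxy-2,6-dimethyl-1-(morpholin-4-yl)hept-6-en-1-one (C2 epimers)
Conditions: 5, LiN(iPr)2, THF, −78 °C; add 4, −78 °C → rt; aq. NH4Cl
Reagents that add atoms: none
Why: Amide‑enolate opening of a terminal epoxide (SN2 at the CH2 carbon) should join C6 to C10 without touching the carbinol centre.

Step 3
Reactants: 6 (4R)-4-hydroxy-2,6-dimethyl-1-(morpholin-4-yl)hept-6-en-1-one
Product: 7 (4R)-4-[(tert-butyldimethylsilyl)oxy]-2,6-dimethyl-1-(morpholin-4-yl)hept-6-en-1-one (C2 epimers)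
Conditions: t-BuMe2SiCl, imidazole, DMF, rt
Reagents that add atoms: tert-butyldimethylsilyl chloride, CC(C)(C)[Si](C)(C)Cl
Why: Silyl ether formation should mask the carbinol as a non‑leaving group that later directs the conjugate addition to the opposite face.

Step 4
Reactants: 7 (4R)-4-[(tert-butyldimethylsilyl)oxy]-2,6-dimethyl-1-(morpholin-4-yl)hept-6-en-1-one; 8 vinylmagnesium bromide
Product: 9 (6R)-6-[(tert-butyldimethylsilyl)oxy]-4,8-dimethylnona-1,8-dien-3-one (C4 epimers)
Conditions: 8 (2.5 equiv), THF, −20 → 0 °C; inverse quench into cold 1 M HCl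
Reagents that add atoms: none
Why: Acyl substitution of a morpholine amide by a Grignard reagent should stop at the ketone because the tetrahedral magnesium adduct survives until the acid quench, which also keeps morpholine from adding to the enone.

Step 5
Reactants: 9 (6R)-6-[(tert-butyldimethylsilyl)oxy]-4,8-dimethylnona-1,8-dien-3-one
Product: 10 (5R)-5-[(tert-butyldimethylsilyl)oxy]-3,7-dimethylcyclohept-2-en-1-one (C7 epimers)
Conditions: second-generation Grubbs catalyst (5 mol%), CH2Cl2 (5 mM), 40 °C
Reagents that add atoms: none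
Why: Ring‑closing metathesis between the vinyl ketone and the 1,1‑disubstituted alkene should give the seven‑membered β‑methyl enone with loss of ethene and without a new stereocentre.

Step 6
Reactants: 10 (5R)-5-[(tert-butyldimethylsilyl)oxy]-3,7-dimethylcyclohept-2-en-1-one
Product: 12 (4S)-4-[(tert-butyldimethylsilyl)oxy]-2,6-dimethylcyclohepta-2,6-dien-1-one, via silyl dienol ether 11 (not isolated)
Conditions: LiN(iPr)2, Me3SiCl, THF, −78 °C; then Pd(OAc)2 (1.1 equiv), MeCN, rt
Reagents that add atoms: chlorotrimethylsilane, C[Si](C)(C)Cl (in 11 only)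
Why: Kinetic α′‑deprotonation/silylation and Saegusa–Ito dehydrogenation should install the second enone double bond and erase the α‑methyl stereocentre, leaving C1 as the only stereocentre.

Step 7
Reactants: 13 3-methylbut-1-yne
Product: 14 2-bromo-3-methylbut-1-ene
Conditions: Et4N[HBr2], CH2Cl2, 40 °C
Reagents that add atoms: tetraethylammonium hydrogen dibromide, CC[N+](CC)(CC)CC.[Br-].Br
Why: Markovnikov hydrobromination of the terminal alkyne should give the 2‑bromo‑1‑alkene.

Step 8
Reactants: 12 (4S)-4-[(tert-butyldimethylsilyl)oxy]-2,6-dimethylcyclohepta-2,6-dien-1-one; 14 2-bromo-3-methylbut-1-ene; 15 acrolein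
Product: 18 (5S,6S,7R)-5-[(tert-butyldimethylsilyl)oxy]-7-[(1R)-1-hydroxyprop-2-en-1-yl]-3,7-dimethyl-6-(3-methylbut-1-en-2-yl)cyclohept-2-en-1-one, via (3-methylbut-1-en-2-yl)magnesium bromide 16 (not isolated), via bromomagnesium enolate 17 (not isolated)
Conditions: 14, Mg, THF, rt; CuBr·SMe2 (20 mol%), then 12, THF, −78 → −40 °C; then 15 (3 equiv), −78 °C; aq. NH4Cl at −78 °C
Reagents that add atoms: magnesium, [Mg] (in 16 and 17 only)
Why: Copper‑catalysed conjugate addition should occur at the less substituted enone terminus C10 anti to the C1 silyloxy group, and the magnesium enolate should add to acrolein (aldol, Zimmerman–Traxler chair with the vinyl group equatorial) anti to the new C10 substituent, setting C10, C6 and C7 relative to C1 in one flask.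

Step 9
Reactants: 18 (5S,6S,7R)-5-[(tert-butyldimethylsilyl)oxy]-7-[(1R)-1-hydroxyprop-2-en-1-yl]-3,7-dimethyl-6-(3-methylbut-1-en-2-yl)cyclohept-2-en-1-one
Product: 19 cyclopentenol–enone (1β-OTBS; C3=C4; 5-oxo; 6α-Me; 7α-OH; C8=C9 bearing iPr; 10β-H; trans-fused)
Conditions: second-generation Hoveyda–Grubbs catalyst (10 mol%), 1,2-dichloroethane (5 mM), 60 °C
Reagents that add atoms: none
Why: The ruthenium alkylidene should load onto the monosubstituted vinyl group at C8, add across the 1,1‑disubstituted C9 alkene to a ruthenacyclobutane and cyclorevert to the C8=C9 double bond while ethene leaves the solution. The closest known reaction type is ring‑closing metathesis of 1,6‑dienes to trisubstituted cyclopent‑2‑en‑1‑ols. The five‑membered ring is closed by alkene–alkene metathesis across C8/C9, a bond that touches neither fusion atom, so the trans C6/C10 relationship from step 8 passes unchanged into a trans‑fused bicycle. No new stereocentre arises, C7 being already in place. The step needs chemoselectivity for the two terminal alkenes over the conjugated, trisubstituted C3=C4 bond and over dimerisation; this should be secured by the low metathesis reactivity of the enone, high dilution and the gauche placement of the two side chains on adjacent ring carbons. The product carries the allylic hydroxyl that steers oxygen to C9 in the next step.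

Step 10
Reactants: 19 cyclopentenol–enone
Product: 20 epoxy ketol (1β-OTBS; C3=C4; 5-oxo; 6α-Me; 7α-OH; 8α,9α-epoxide; 9β-iPr; 10β-H)
Conditions: VO(acac)2 (5 mol%), t-BuOOH, CH2Cl2, 0 °C → rt
Reagents that add atoms: tert-butyl hydroperoxide, CC(C)(C)OO
Why: Hydroxyl‑directed vanadium‑catalysed epoxidation should deliver oxygen to the cyclopentene face syn to the C7 hydroxyl (α), which sets the C9–O bond, while the electron‑poor C3=C4 bond stays inert.

Step 11
Reactants: 20 epoxy ketol
Product: 21 epoxy diol (1β-OTBS; C3=C4; 5β-OH; 6α-Me; 7α-OH; 8α,9α-epoxide; 9β-iPr; 10β-H)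
Conditions: Me4NBH(OAc)3 (6 equiv), MeCN/AcOH (2:1), −30 °C
Reagents that add atoms: none
Why: Evans–Saksena reduction should deliver hydride intramolecularly from the C7‑bound acetoxyborohydride to the α face of the C5 carbonyl (O7–C7–C6–C5 gauche, C8 anti to C5), giving the 1,3‑anti diol, i.e. the β‑hydroxyl at C5.

Step 12
Reactants: 21 epoxy diol
Product: 22 triol (1β-OTBS; C3=C4; 5β-OH; 6α-Me; 7α-OH; 9α-OH; 9β-iPr; 10β-H)
Conditions: LiEt3BH (5 equiv), THF, 0 °C → rt; aq. NH4Cl
Reagents that add atoms: none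
Why: SN2 hydride opening of the trisubstituted epoxide at the less substituted carbon C8 should leave the oxygen on C9 with its configuration, unveiling the cis‑1,3‑diol.

Step 13
Reactants: 22 triol; 23 angelic acid
Product: 26 C5 monoangelate (1β-OTBS; C3=C4; 5β-OAng; 6α-Me; 7α-OH; 9α-OH; 9β-iPr; 10β-H), via C7/C9 phenylboronate 24 (not isolated), via C5-angeloyl phenylboronate 25 (not isolated)
Conditions: PhB(OH)2 (1.05 equiv), 4 Å MS, toluene, rt; then mixed anhydride from 23, 2,4,6-Cl3C6H2COCl, Et3N (toluene, rt), 80 °C; then pinacol, rt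
Reagents that add atoms: phenylboronic acid, OB(O)c1ccccc1 (in 24 and 25 only)
Why: A cyclic boronate should form across the cis‑1,3 C7/C9 diol (a known transient protection of cis‑cyclopentane‑1,3‑diols), so the Yamaguchi‑type mixed anhydride esterifies only the C5 hydroxyl with the (Z)‑geometry intact, and pinacol then removes the boron.

Step 14
Reactants: 26 C5 monoangelate
Product: 27 diol-alcohol (1β-OH; C3=C4; 5β-OAng; 6α-Me; 7α-OH; 9α-OH; 9β-iPr; 10β-H)
Conditions: HF·pyridine, pyridine/THF, 0 °C → rt
Reagents that add atoms: none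
Why: Fluoride‑mediated desilylation under buffered acidic conditions should free the C1 hydroxyl without base‑induced acyl migration.

Step 15
Reactants: 27 diol-alcohol; 23 angelic acid
Product: 28 target, (1R,3R,3aS,4S,8R,8aR)-1,3-dihydroxy-6,8a-dimethyl-3-(propan-2-yl)-1,2,3,3a,4,5,8,8a-octahydroazulene-4,8-diyl bis[(2Z)-2-methylbut-2-enoate]
Conditions: mixed anhydride from 23 (1.3 equiv), 2,4,6-Cl3C6H2COCl, Et3N, toluene, rt; then 27, 60 °C
Reagents that add atoms: none
Why: Yamaguchi‑type esterification should take the least hindered secondary hydroxyl (C1), since the C7 hydroxyl is neopentylic and cis to the angular methyl and the C9 hydroxyl is tertiary.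

**Compound list**

1 | (S)-epichlorohydrin, (2S)-2-(chloromethyl)oxirane | ClC[C@@H]1CO1 | starting material
2 | isopropenylmagnesium bromide | C=C(C)[Mg]Br | starting material
3 | (2S)-1-chloro-4-methylpent-4-en-2-ol (chlorohydrin) | ClC[C@@H](O)CC(C)=C | intermediate (not isolated)
4 | (2S)-2-(2-methylprop-2-en-1-yl)oxirane | C=C(C)C[C@H]1CO1 | intermediate
5 | 4-propanoylmorpholine | CCC(=O)N1CCOCC1 | starting material
6 | (4R)-4-hydroxy-2,6-dimethyl-1-(morpholin-4-yl)hept-6-en-1-one | C=C(C)C[C@H](O)CC(C)C(=O)N1CCOCC1 | intermediate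
7 | (4R)-4-[(tert-butyldimethylsilyl)oxy]-2,6-dimethyl-1-(morpholin-4-yl)hept-6-en-1-one | C=C(C)C[C@H](O[Si](C)(C)C(C)(C)C)CC(C)C(=O)N1CCOCC1 | intermediate
8 | vinylmagnesium bromide | C=C[Mg]Br | starting material
9 | (6R)-6-[(tert-butyldimethylsilyl)oxy]-4,8-dimethylnona-1,8-dien-3-one | C=CC(=O)C(C)C[C@@H](O[Si](C)(C)C(C)(C)C)CC(C)=C | intermediate
10 | (5R)-5-[(tert-butyldimethylsilyl)oxy]-3,7-dimethylcyclohept-2-en-1-one | O=C1C=C(C)C[C@H](O[Si](C)(C)C(C)(C)C)CC1C | intermediate
11 | tert-butyl{[(1S)-3,6-dimethyl-4-(trimethylsilyloxy)cyclohepta-3,5-dien-1-yl]oxy}dimethylsilane (silyl dienol ether) | C[Si](C)(C)OC1=C(C)C[C@@H](O[Si](C)(C)C(C)(C)C)CC(C)=C1 | intermediate (not isolated)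
12 | (4S)-4-[(tert-butyldimethylsilyl)oxy]-2,6-dimethylcyclohepta-2,6-dien-1-one | CC1=C[C@@H](O[Si](C)(C)C(C)(C)C)CC(C)=CC1=O | intermediate
13 | 3-methylbut-1-yne | CC(C)C#C | starting material
14 | 2-bromo-3-methylbut-1-ene | C=C(Br)C(C)C | intermediate
15 | acrolein | C=CC=O | starting material
16 | (3-methylbut-1-en-2-yl)magnesium bromide | C=C([Mg]Br)C(C)C | intermediate (not isolated)
17 | bromomagnesium enolate of the conjugate adduct (C5–OMgBr, C5=C6; 10α-alkenyl; 1β-OTBS) | Br[Mg]OC1=C(C)[C@H](C(=C)C(C)C)[C@@H](O[Si](C)(C)C(C)(C)C)CC(C)=C1 | intermediate (not isolated)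
18 | (5S,6S,7R)-5-[(tert-butyldimethylsilyl)oxy]-7-[(1R)-1-hydroxyprop-2-en-1-yl]-3,7-dimethyl-6-(3-methylbut-1-en-2-yl)cyclohept-2-en-1-one | CC(C)(C)[Si](C)(C)O[C@H]1CC(C)=CC(=O)[C@@](C)([C@H](O)C=C)[C@@H]1C(=C)C(C)C | intermediate
19 | cyclopentenol–enone (1β-OTBS; C3=C4; 5-oxo; 6α-Me; 7α-OH; C8=C9–iPr; 10β-H) | CC(C)(C)[Si](C)(C)O[C@H]1CC(C)=CC(=O)[C@@]2(C)[C@H](O)C=C(C(C)C)[C@H]12 | intermediate
20 | epoxy ketol (as 19 with 8α,9α-epoxide) | CC(C)(C)[Si](C)(C)O[C@H]1CC(C)=CC(=O)[C@@]2(C)[C@H](O)[C@@H]3O[C@]3(C(C)C)[C@H]12 | intermediate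
21 | epoxy diol (as 20 with 5β-OH) | CC(C)(C)[Si](C)(C)O[C@H]1CC(C)=C[C@@H](O)[C@@]2(C)[C@H](O)[C@@H]3O[C@]3(C(C)C)[C@H]12 | intermediate
22 | triol (1β-OTBS; 5β-OH; 7α-OH; 9α-OH; 9β-iPr) | CC(C)(C)[Si](C)(C)O[C@H]1CC(C)=C[C@@H](O)[C@@]2(C)[C@H](O)C[C@@](O)(C(C)C)[C@H]12 | intermediate
23 | angelic acid, (2Z)-2-methylbut-2-enoic acid | C/C=C(/C)C(=O)O | starting material
24 | C7/C9 cyclic phenylboronate of 22 | CC(C)(C)[Si](C)(C)O[C@H]1CC(C)=C[C@@H](O)[C@@]2(C)[C@H]3C[C@@](OB(c4ccccc4)O3)(C(C)C)[C@H]12 | intermediate (not isolated)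
25 | C5 angelate of boronate 24 | CC(C)(C)[Si](C)(C)O[C@H]1CC(C)=C[C@@H](OC(=O)/C(C)=C\C)[C@@]2(C)[C@H]3C[C@@](OB(c4ccccc4)O3)(C(C)C)[C@H]12 | intermediate (not isolated)
26 | C5 monoangelate (1β-OTBS; 7α-OH; 9α-OH) | CC(C)(C)[Si](C)(C)O[C@H]1CC(C)=C[C@@H](OC(=O)/C(C)=C\C)[C@@]2(C)[C@H](O)C[C@@](O)(C(C)C)[C@H]12 | intermediate
27 | C5 monoangelate with free 1β-OH | O[C@H]1CC(C)=C[C@@H](OC(=O)/C(C)=C\C)[C@@]2(C)[C@H](O)C[C@@](O)(C(C)C)[C@H]12 | intermediate
28 | (1R,3R,3aS,4S,8R,8aR)-1,3-dihydroxy-6,8a-dimethyl-3-(propan-2-yl)-1,2,3,3a,4,5,8,8a-octahydroazulene-4,8-diyl bis[(2Z)-2-methylbut-2-enoate] | C/C=C(/C)C(=O)O[C@H]1CC(C)=C[C@@H](OC(=O)/C(C)=C\C)[C@@]2(C)[C@H](O)C[C@@](O)(C(C)C)[C@H]12 | target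

**Summary**

Total step count: 15. Longest linear sequence: 14 steps (steps 1–6 and 8–15; step 7 is a side branch).

Steps most likely to fail:

Step 8. The congested magnesium aldolate may equilibrate by retro‑aldol, or the aldol may run through open transition states, so that control at C7 is lost. The fallback sets out from 12 and comes back at 18. The coupling is run as in step 8 and the crude C7‑epimer mixture is oxidised with Dess–Martin periodinane to the vinyl ketone F1. F1 is then reduced under reagent control with (S)-2-methyl-CBS-oxazaborolidine and catecholborane at −78 °C, the quaternary C6 acting as the large group, which should return 18 as a single C7 epimer.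

Step 11. The tertiary epoxide may open under the long exposure to acetic acid before the slow directed reduction of the hindered conjugated ketone is complete. The fallback sets out from 20 and comes back at 22. An Evans–Tishchenko reduction under neutral conditions (SmI2 cat., acetaldehyde, THF, −10 °C) should transfer hydride from the C7 hemiacetal to the α face of C5 and give the C5‑hydroxy C7‑acetate F2. LiEt3BH then cleaves the acetate and opens the epoxide at C8 in one operation, giving 22.

Step 13. Esterification of the hindered allylic C5 hydroxyl may be slow enough that the activated angelate isomerises to the tiglate or the boronate scrambles on heating. The fallback sets out from 24 and comes back at 25 (then 26 as before). The C5 hydroxyl is esterified with the unhindered 2-[bis(2,2,2-trifluoroethoxy)phosphoryl]propanoic acid (DCC, DMAP) to the phosphonate ester F3. A Still–Gennari olefination with acetaldehyde (KN(SiMe3)2, 18-crown-6, THF, −78 °C) then builds the (Z)‑2‑methylbut‑2‑enoate on the oxygen, giving 25.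

**Further compounds**

F1 | step 8 | (5S,6S,7R)-5-[(tert-butyldimethylsilyl)oxy]-3,7-dimethyl-6-(3-methylbut-1-en-2-yl)-7-(prop-2-enoyl)cyclohept-2-en-1-one | CC(C)(C)[Si](C)(C)O[C@H]1CC(C)=CC(=O)[C@@](C)(C(=O)C=C)[C@@H]1C(=C)C(C)C
F2 | step 11 | C7 acetate of epoxy diol 21 (1β-OTBS; 5β-OH; 7α-OAc; 8α,9α-epoxide) | CC(C)(C)[Si](C)(C)O[C@H]1CC(C)=C[C@@H](O)[C@@]2(C)[C@H](OC(C)=O)[C@@H]3O[C@]3(C(C)C)[C@H]12
F3 | step 13 | C5 2-[bis(2,2,2-trifluoroethoxy)phosphoryl]propanoate of boronate 24 | CC(C)(C)[Si](C)(C)O[C@H]1CC(C)=C[C@@H](OC(=O)C(C)P(=O)(OCC(F)(F)F)OCC(F)(F)F)[C@@]2(C)[C@H]3C[C@@](OB(c4ccccc4)O3)(C(C)C)[C@H]12
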